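## The problem

Target 33 is an eremophilane ester; eremophilane numbering is used throughout (ring A: C1–C5 and C10; ring B: C5–C10; C11–C13 on C7, C14 on C5, C15 on C4), and β is the face that carries C14. Rings A and B are cis-fused through the quaternary C5 and the methine C10, so the decalin is conformationally mobile and has no fixed convex face. Five stereocentres must be set (3R,4R,5R,9R,10S): C14, C15, H-10 and the C9 hydroxyl are β, the C3 ester oxygen is α. C5 and C10 have nothing to lean on and must be set absolutely; C4 can be derived from C3, because hydroxyl-directed hydrogenation of a C4(15) methylene places C15 trans to the C3 oxygen; C3 and C9 cannot be derived safely from the ring fusion, since the two chair–chair forms of the unsubstituted bicycle are close in energy and shield opposite faces at both carbons. One of the two therefore needs reagent control, after which equatorial substituents at C3 and C4 lock the bicycle and let the ring fusion control C9. Three groups are fragile: the (Z)-4-hydroxy-enone C12–C11=C7–C8, which closes to a hemiketal and dehydrates to a furan in acid and whose tetrasubstituted alkene has no geometric bias when C12 is protected; the C8/C9 α-ketol (epimerisation and ketol shift in base); and the trienoate (strong base, light, electrophilic oxidants). Two features open the structure: in ring B the quaternary C5 lies para to the C8 carbonyl between C6–C7 and C9–C10, the retron of a 4,4-disubstituted cyclohexa-2,5-dienone with a mirror plane through C5 and C8, and C1 is bonded to its β-carbon C10, so a C5-bound chain ending in an alkenyl metal at C1 can close ring A while a chiral catalyst chooses one enone arm; and the hydroxy-enone is the oxidatively opened form of a 3-methylfuran fused at C7–C8, which fixes the Z geometry and masks C8 and C12.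

## Retrosynthesis

The last bond made is C9–O: 33 is traced to the C12 silyl ether 30 through enol ether 31 and its epoxide 32. An earlier C9 oxidation is rejected because the α-ketol is the most base-sensitive group, and because only at this stage do the equatorial C3 ester and C15 methyl hold the bicycle in the form in which C4 lies axially over the α face of ring B. The precursor has one stereocentre and one free hydroxyl fewer. The forward step must enolise towards C9 rather than C12 or C13 and must oxidise the enol ether in the presence of the triene.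

The hydroxy-enone of 30 and 29 is traced to the furan of 26, through keto enal 28 and endoperoxide 27. A direct aldol condensation at C7 would give both alkene isomers; the furan guarantees that C12 and C8 are cis, and it is inert to the base, titanium and boron reagents needed in ring A. The precursor has no sensitive group. The forward step needs an oxidant that prefers the furan to the triene and a reduction that takes the aldehyde and leaves the C8 ketone.

The C3–O ester bond is cut next: 26 comes from alcohol 20 and acid 24; 24 comes from ester 23, made from 21 and 22 by forming C4'=C5'. Esterifying before ring B is opened means that 20 has a single hydroxyl and needs no protecting group. The forward step is the acylation of a hindered equatorial secondary alcohol.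

In 20, C4–H is traced to the C4(15) methylene of 19 and C3–H to ketone 18. 18 comes from alcohols 17, these from the C4 ketone 16 by methylenation, and 16 from 15 by oxidation of the only enolisable position, C3. The route passes through ketone 18 because the hydroxylation of 15 cannot be expected to choose a face, whereas a catalyst-controlled reduction of 18 can; the directed hydrogenation then sets C4 from C3. With ring B held as a furan, C4 is the only carbonyl during methylenation and C3 the only one during reduction.

The furan of 15 is cut at C7–C11 and O–C8, giving the enol ether 12 and the three-carbon ketone 13 through aldol adduct 14. 12 comes from enedione 10 through 11: the isolated C1=C2 alkene is saturated and the enone is converted into its enol ether, which distinguishes C7 from C9. Only chemoselectivity is asked of these steps.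

10 is opened at C1–C10 to dienone 9. This is the strategic cut: it removes ring A and both ring-fusion stereocentres and leaves an achiral precursor, whereas cutting C5–C10 or C4–C5 would keep a stereocentre in the precursor. The forward reaction is an enantioselective reductive Heck cyclisation in which the catalyst chooses the enone arm and the tether enforces the cis fusion.

9 comes from carbinol 8 and this from diene 7 by oxidation of the ring methylene; the carbinol is oxidised afterwards so that the base-labile 4-acyl dienone is formed last. The (Z)-bromoalkene of 7 is traced through bromoalkyne 6 to alkyne 5, the adduct of 4 and aldehyde 3. 3 comes from nitrile 2, the reductive methylation product of 1, which supplies ring B, C5 and C14 in one step.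

## Roads not taken

Alternative 1: The cut runs through C5–C10 and C3–C4 and opens both rings to trienone A1, in which a 1-benzyloxy diene (C10=C1–C2=C3) is linked through C9–C6 to an (E)-enone (C4=C5); the C9 silyl ether would come from a chiral-pool amino acid. Heating or Lewis acid activation should close rings A and B in one intramolecular Diels–Alder step to octalone A2.
- Merits: C3, C4, C5 and C10 arise together. The cis C14/C15 methyls are written into the enone geometry and the C3–O/C10 relationship into the diene, so neither a catalyst-controlled reduction nor a directed hydrogenation is needed. For ring A this road is better than the chosen plan, which spends steps 11–15 on C3 and C4.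
- Weak points: the dienophile carbon that becomes C5 is fully substituted and the diene is an acid-sensitive enol ether, so the cycloaddition is slow and Lewis acid help is limited. Facial and endo/exo selectivity rest on the single C9 centre. Above all, the ketone of A2 sits at C6, whereas 33 needs C8=O with C6 as CH2, so a carbonyl transposition across C7 is added to the side-chain work.
- Comparison: against the ring A economy of A2 the chosen plan sets absolute control by a catalyst from an achiral precursor, and a ketone already at C8 with an enone marking C7.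

Alternative 2: The cut is at C5–C6, with C3–C8 reconnected, and leads to the bicyclo[2.2.2]octenol A3, the vinyl adduct of a masked o-benzoquinone cycloadduct. Its potassium alkoxide should undergo an anionic oxy-Cope rearrangement that forms C5–C6, breaks C3–C8 and gives the cis-decalin ketal ketone A4.
- Merits: the road is very short. A4 already holds the C8 ketone, C9 at the oxidation level of oxygen, C15 on a C3=C4 alkene and the cis fusion. The C9 ketal blocks enolisation on that side, so C7 is addressed without the hydrosilylation of step 9. In steps to the decalin and in regiocontrol at C7 it is better than the chosen plan.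
- Weak points: A3 is formed as a racemate, so absolute configuration needs an auxiliary or a resolution. C9 is a masked ketone next to the C8 ketone, so two neighbouring carbonyls must be told apart and C9 reduced from the right face. Hydroboration of C3=C4 would have to deliver C3–OH and C4–H from the concave α face next to C5 with nothing to direct it.
- Comparison: the chosen plan sets against this an absolute configuration from the catalyst and a C4 centre set by a directed hydrogenation.

Alternative 3: The cut is at C4–C5 and leads to phenol A5, whose C1–C4 chain carries the C3 silyl ether and a C4 mesylate, both from a chiral-pool hydroxy acid. With a hindered potassium alkoxide the phenolate should attack the mesylate through its para carbon with inversion at C4, closing ring A to dienone A6.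
- Merits: C3 and C4 are fixed before ring closure, C4 by a stereospecific substitution. This is more secure than the reduction of step 14 followed by hydrogenation. The C9 oxygen comes in with the arene and ring B appears as a dienone with the C8 ketone. For ring A this road is better.
- Weak points: a quaternary carbon must form by attack of a phenolate carbon on a secondary sulfonate, where O-alkylation and elimination compete. The C5 configuration rests on a conformational preference of the transition state. C10 stays sp2: syn hydrogenation of C9=C10 would put O-9 and H-10 trans, so a later C9 epimerisation is needed. The C7 side chain is still missing.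
- Comparison: the chosen plan sets against this a single catalytic step that forms C5 and C10 together, with the cis outcome enforced by the tether.

Key step: step 8

Assumption: the antipode of the bisphosphine that gives 10 in the (4aS,8aS) series is fixed in the first experiments; metalated species made and consumed within one operation (enolates, carbanions, metal alkoxides) are described in the Why lines and not numbered.

## Route

Step 1
Reactants: 1 benzonitrile
Product: 2 1-methylcyclohexa-2,5-diene-1-carbonitrile
Conditions: Li, NH3/THF, t-BuOH (1 equiv), −78 °C; then MeI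
Reagents that add atoms: iodomethane, CI
Why: Birch reductive alkylation; reduction and protonation at the para carbon give the nitrile-stabilised cyclohexadienyl anion, which is methylated at the ipso carbon and so delivers the quaternary carbon (later C5 with C14) and the 1,4-diene of ring B.

Step 2
Reactants: 2 1-methylcyclohexa-2,5-diene-1-carbonitrile
Product: 3 1-methylcyclohexa-2,5-diene-1-carbaldehyde
Conditions: i-Bu2AlH, CH2Cl2, −78 °C; then 1 M HCl, 0 °C
Reagents that add atoms: water, O
Why: Partial reduction of the nitrile stops at the N-aluminoimine, which is hydrolysed to the aldehyde; without an α-hydrogen the aldehyde can neither enolise nor shift its double bonds.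

Step 3
Reactants: 3 1-methylcyclohexa-2,5-diene-1-carbaldehyde; 4 propargyl bromide
Product: 5 1-(1-methylcyclohexa-2,5-dien-1-yl)but-3-yn-1-ol (racemic)
Conditions: Zn, THF/sat. aq. NH4Cl, 0 °C to rt
Reagents that add atoms: none
Why: Barbier propargylation; the allenylzinc bromide formed in situ adds through its γ-carbon to give the homopropargylic alcohol, and the racemic carbinol centre (later C4) is removed in step 7.

Step 4
Reactants: 5 1-(1-methylcyclohexa-2,5-dien-1-yl)but-3-yn-1-ol
Product: 6 4-bromo-1-(1-methylcyclohexa-2,5-dien-1-yl)but-3-yn-1-ol (racemic)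
Conditions: N-bromosuccinimide, AgNO3 (10 mol%), acetone, rt, dark
Reagents that add atoms: N-bromosuccinimide, O=C1CCC(=O)N1Br
Why: Silver-catalysed bromination of the terminal alkyne through the silver acetylide; the ionic, dark conditions leave the 1,4-diene alone.

Step 5
Reactants: 6 4-bromo-1-(1-methylcyclohexa-2,5-dien-1-yl)but-3-yn-1-ol
Product: 7 (Z)-4-bromo-1-(1-methylcyclohexa-2,5-dien-1-yl)but-3-en-1-ol (racemic)
Conditions: 2-nitrobenzenesulfonohydrazide, Et3N, THF/i-PrOH, rt
Reagents that add atoms: none
Why: Diimide released in situ adds hydrogen syn to the bromoalkyne and gives the (Z)-bromoalkene; haloalkynes are reduced much faster than unstrained 1,2-disubstituted alkenes, which protects the ring diene.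

Step 6
Reactants: 7 (Z)-4-bromo-1-(1-methylcyclohexa-2,5-dien-1-yl)but-3-en-1-ol
Product: 8 4-[(Z)-4-bromo-1-hydroxybut-3-en-1-yl]-4-methylcyclohexa-2,5-dien-1-one (racemic)
Conditions: Rh2(C6H10NO)4 (dirhodium tetrakis(caprolactamate), 1 mol%), t-BuOOH (70% aq.), CH2Cl2, rt
Reagents that add atoms: tert-butyl hydroperoxide, CC(C)(C)OO
Why: Catalytic allylic oxidation; peroxyl radicals abstract the doubly allylic ring hydrogen, the pentadienyl radical is captured at its central carbon because both termini adjoin the quaternary carbon, and the mixed peroxide collapses to the cross-conjugated dienone. Any oxidation of the carbinol at this stage is harmless because step 7 completes it.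

Step 7
Reactants: 8 4-[(Z)-4-bromo-1-hydroxybut-3-en-1-yl]-4-methylcyclohexa-2,5-dien-1-one
Product: 9 4-[(Z)-4-bromobut-3-enoyl]-4-methylcyclohexa-2,5-dien-1-one
Conditions: DMP (1,1,1-triacetoxy-1,1-dihydro-1,2-benziodoxol-3(1H)-one), NaHCO3, CH2Cl2, 0 °C
Reagents that add atoms: none
Why: Buffered periodinane oxidation of a neopentyl secondary alcohol; the neutral conditions spare the dienone and the skipped bromoalkenyl ketone, and 9 is used at once because nucleophiles can cleave its acyl group with release of a phenolate.

Step 8
Reactants: 9 4-[(Z)-4-bromobut-3-enoyl]-4-methylcyclohexa-2,5-dien-1-one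
Product: 10 (4aS,8aS)-8a-methyl-2,4a,5,8a-tetrahydronaphthalene-1,6-dione
Conditions: Pd(OAc)2 (5 mol%), BINAP (6 mol%, enantiomer giving the (4aS,8aS) series), HCO2Na (2 equiv), DMF, 60 °C
Reagents that add atoms: none
Why: Zerovalent palladium, formed in situ from Pd(OAc)2 and the bisphosphine, inserts into the C1–Br bond with retention of the Z geometry. The alkenylpalladium bromide adds syn across C9=C10 of one of the two enantiotopic enone arms in a 6-exo-trig carbopalladation, which forms C1–C10, closes ring A and leaves palladium at C9 as a palladium enolate. The only hydrogen on C10 is anti to palladium, so β-hydride elimination is closed; formate replaces bromide, loses CO2, and the palladium hydride delivers hydrogen to C9 and returns zerovalent palladium. The closest known reaction type is the palladium-catalysed enantioselective desymmetrising reductive Heck cyclisation of halide-tethered 4,4-disubstituted cyclohexadienones. C5 and C10 become stereogenic in the same insertion: the chiral ligand decides which arm reacts and thereby both absolute configurations, while the three-atom tether C4–C3–C2 can reach C10 only on its own face of C5, which fixes the cis fusion. The step needs arm selectivity (ligand), retention of the Z alkene (an E alkene cannot reach C10) and insertion faster than formate reduction of the alkenylpalladium, which the close, electron-poor enone favours. The nearly neutral formate medium is chosen because 9 loses its acyl group to stronger nucleophiles. Should C1=C2 move into conjugation with C4 after ring closure, the material still converges on 11 in step 9.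

Step 9
Reactants: 10 (4aS,8aS)-8a-methyl-2,4a,5,8a-tetrahydronaphthalene-1,6-dione
Product: 12 cis-8a-methyl-6-(triethylsilyloxy)-3,4,4a,5,8,8a-hexahydronaphthalen-1(2H)-one, via dihydro dione 11 (not isolated)
Conditions: RhCl(PPh3)3 (5 mol%), H2 (1 atm), benzene, rt; then Et3SiH, 50 °C
Reagents that add atoms: triethylsilane, CC[SiH](CC)CC
Why: The rhodium catalyst first hydrogenates the isolated cis-disubstituted C1=C2 alkene, which reacts faster than the conjugated C6=C7 alkene next to the quaternary C5, and then effects 1,4-hydrosilylation of the enone. The silyl enol ether fixes enolisation of C8 towards C7 and masks C8.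

Step 10
Reactants: 12 cis-8a-methyl-6-(triethylsilyloxy)-3,4,4a,5,8,8a-hexahydronaphthalen-1(2H)-one; 13 1-(tert-butyldimethylsilyloxy)propan-2-one
Product: 15 cis-3,4a-dimethyl-4a,6,7,8,8a,9-hexahydronaphtho[2,3-b]furan-5(4H)-one (8,12-epoxy-15-noreremophila-7,11-dien-4-one), via aldol adduct 14 (not isolated)
Conditions: TiCl4, CH2Cl2, −78 °C; then 2 M HCl, THF, 50 °C
Reagents that add atoms: none
Why: Mukaiyama aldol addition of C7 to ketone 13 forms C7–C11; acid then removes the silyl group, the C12 hydroxyl closes onto C8 and two dehydrations aromatise the ring (Paal–Knorr-type cyclodehydration). The C7 and C11 stereocentres of 14 are lost, and the hindered C4 ketone takes no part.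

Step 11
Reactants: 15 cis-3,4a-dimethyl-4a,6,7,8,8a,9-hexahydronaphtho[2,3-b]furan-5(4H)-one
Product: 16 3-hydroxy-8,12-epoxy-15-noreremophila-7,11-dien-4-one (both C3 epimers)
Conditions: KN(SiMe3)2, THF, −78 °C; then 2-(phenylsulfonyl)-3-phenyloxaziridine; sat. aq. NH4Cl
Reagents that add atoms: 2-(phenylsulfonyl)-3-phenyloxaziridine, O=S(=O)(c1ccccc1)N1OC1c1ccccc1
Why: Enolate hydroxylation; C4 is the only carbonyl and C3 its only enolisable position, and the neutral furan is not attacked by the N-sulfonyloxaziridine. No facial selectivity is required because C3 is re-set in step 14.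

Step 12
Reactants: 16 3-hydroxy-8,12-epoxy-15-noreremophila-7,11-dien-4-one
Product: 17 8,12-epoxyeremophila-4(15),7,11-trien-3-ol (both C3 epimers)
Conditions: (C5H5)2Ti(CH3)2 (3 equiv), toluene, 70 °C, dark
Reagents that add atoms: dimethyltitanocene, C[Ti](C)(C1C=CC=C1)C1C=CC=C1
Why: Carbonyl methylenation by the titanium methylidene formed on heating; this non-basic reagent suits a hindered, enolisable ketone, and the excess allows for the free hydroxyl. C15 is introduced while ring B offers no second carbonyl.

Step 13
Reactants: 17 8,12-epoxyeremophila-4(15),7,11-trien-3-ol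
Product: 18 8,12-epoxyeremophila-4(15),7,11-trien-3-one
Conditions: DMP, NaHCO3, CH2Cl2, 0 °C
Reagents that add atoms: none
Why: Periodinane oxidation of the allylic alcohol converges both C3 epimers on one enone; under buffered conditions the furan is not oxidised.

Step 14
Reactants: 18 8,12-epoxyeremophila-4(15),7,11-trien-3-one
Product: 19 (3R)-8,12-epoxyeremophila-4(15),7,11-trien-3-ol (3α-hydroxyl)
Conditions: (S)-1-methyl-3,3-diphenyltetrahydro-1H,3H-pyrrolo[1,2-c][1,3,2]oxazaborole (20 mol%), BH3·SMe2, toluene, −40 °C; then MeOH
Reagents that add atoms: none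
Why: CBS reduction; the oxazaborolidine binds the only carbonyl anti to the larger alkenyl arm (C4) and delivers hydride to one face, which should give the (3R)-alcohol by analogy with aryl and alkenyl ketones. Catalyst control is used because the mobile cis-decalin gives no dependable bias at C3.

Step 15
Reactants: 19 (3R)-8,12-epoxyeremophila-4(15),7,11-trien-3-ol
Product: 20 8,12-epoxyeremophila-7,11-dien-3α-ol (4β,5β-dimethyl, 10β-H)
Conditions: [Ir(cod)(PCy3)(py)]PF6 (5 mol%), H2 (1 atm), CH2Cl2, 0 °C
Reagents that add atoms: none
Why: Hydroxyl-directed hydrogenation; the iridium centre is held by the C3 hydroxyl and adds hydrogen to the α face of C4=C15, so C15 ends β, trans to the C3 oxygen and cis to C14. The aromatic furan is not reduced under these conditions.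

Step 16
Reactants: 21 (E)-non-3-en-2-one; 22 triethyl 4-phosphonocrotonate
Product: 23 ethyl (2E,4E,6E)-5-methyldodeca-2,4,6-trienoate
Conditions: LiN(SiMe3)2, THF, −78 °C to rt
Reagents that add atoms: none
Why: Vinylogous Horner–Wadsworth–Emmons olefination; the γ-carbon of the phosphonate anion attacks the ketone and elimination forms C4'=C5', the E isomer being favoured with the larger alkenyl group trans to the chain. The C2' and C6' alkenes are carried in with E geometry.

Step 17
Reactants: 23 ethyl (2E,4E,6E)-5-methyldodeca-2,4,6-trienoate
Product: 24 (2E,4E,6E)-5-methyldodeca-2,4,6-trienoic acid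
Conditions: LiOH, THF/MeOH/H2O, rt; then 1 M HCl
Reagents that add atoms: lithium hydroxide, [Li+].[OH-]
Why: Ester saponification; the conjugated triene has no acidic position that would let the alkenes move under aqueous hydroxide at room temperature.

Step 18
Reactants: 20 8,12-epoxyeremophila-7,11-dien-3α-ol; 24 (2E,4E,6E)-5-methyldodeca-2,4,6-trienoic acid
Product: 26 8,12-epoxyeremophila-7,11-dien-3α-yl (2E,4E,6E)-5-methyldodeca-2,4,6-trienoate, via mixed anhydride 25 (not isolated)
Conditions: 2,4,6-trichlorobenzoyl chloride, Et3N, THF, rt; then 20, 4-(dimethylamino)pyridine, toluene, rt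
Reagents that add atoms: none
Why: Yamaguchi esterification; acyl transfer from the mixed anhydride through the acylpyridinium acylates the hindered equatorial C3 hydroxyl with retention, and 20 has no other hydroxyl.

Step 19
Reactants: 26 8,12-epoxyeremophila-7,11-dien-3α-yl (2E,4E,6E)-5-methyldodeca-2,4,6-trienoate
Product: 29 (7(11)Z)-12-hydroxy-8-oxoeremophil-7(11)-en-3α-yl (2E,4E,6E)-5-methyldodeca-2,4,6-trienoate, via furan endoperoxide 27 (not isolated), via keto enal 28 (not isolated)
Conditions: O2, 5,10,15,20-tetraphenylporphyrin (cat.), hν (>500 nm), CH2Cl2, −78 °C; Me2S; then LiAlH(Ot-Bu)3, THF, −78 °C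
Reagents that add atoms: dioxygen, O=O
Why: Singlet oxygen adds [4+2] to the electron-rich furan far faster than to the ester-deactivated triene, and reduction of the endoperoxide gives the keto enal with the Z geometry dictated by the ring. The hindered aluminium hydride reduces the aldehyde in preference to the C8 ketone, and the resulting C12 alkoxide can rest on C8 as a hemiketal.

Step 20
Reactants: 29 (7(11)Z)-12-hydroxy-8-oxoeremophil-7(11)-en-3α-yl (2E,4E,6E)-5-methyldodeca-2,4,6-trienoate
Product: 30 (7(11)Z)-8-oxo-12-(triethylsilyloxy)eremophil-7(11)-en-3α-yl (2E,4E,6E)-5-methyldodeca-2,4,6-trienoate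
Conditions: Et3SiCl, imidazole, CH2Cl2, 0 °C
Reagents that add atoms: chlorotriethylsilane, CC[Si](Cl)(CC)CC
Why: Silylation of the primary C12 hydroxyl traps the open hydroxy-enone form and prevents its return to the furan under the Lewis acidic conditions of the next step.

Step 21
Reactants: 30 (7(11)Z)-8-oxo-12-(triethylsilyloxy)eremophil-7(11)-en-3α-yl (2E,4E,6E)-5-methyldodeca-2,4,6-trienoate
Product: 33 (3R,4R,5R,9R,10S,7(11)Z)-9,12-dihydroxy-8-oxoeremophil-7(11)-en-3-yl (2E,4E,6E)-5-methyldodeca-2,4,6-trienoate, via silyl dienol ether 31 (not isolated), via silyloxy epoxide 32 (not isolated)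
Conditions: Et3SiOTf, Et3N, CH2Cl2, −78 °C; dimethyldioxirane, acetone, −78 °C; then HF·pyridine, pyridine, THF, 0 °C
Reagents that add atoms: dimethyldioxirane, CC1(C)OO1
Why: Rubottom oxidation; soft enolisation removes an α' hydrogen at C9, the dioxirane epoxidises the electron-rich enol ether from the β face because the locked ring A places C4 axially over the α face of ring B, and buffered fluoride opens the silyloxy epoxide to the 9β-hydroxy ketone and frees the C12 hydroxyl. The 9β hydroxyl is equatorial, so kinetic and thermodynamic preference should agree.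

## Compound list

1 | benzonitrile | N#Cc1ccccc1 | starting material
2 | 1-methylcyclohexa-2,5-diene-1-carbonitrile | CC1(C#N)C=CCC=C1 | intermediate
3 | 1-methylcyclohexa-2,5-diene-1-carbaldehyde | CC1(C=O)C=CCC=C1 | intermediate
4 | propargyl bromide (3-bromoprop-1-yne) | C#CCBr | starting material
5 | 1-(1-methylcyclohexa-2,5-dien-1-yl)but-3-yn-1-ol (racemic) | CC1(C(O)CC#C)C=CCC=C1 | intermediate
6 | 4-bromo-1-(1-methylcyclohexa-2,5-dien-1-yl)but-3-yn-1-ol (racemic) | CC1(C(O)CC#CBr)C=CCC=C1 | intermediate
7 | (Z)-4-bromo-1-(1-methylcyclohexa-2,5-dien-1-yl)but-3-en-1-ol (racemic) | CC1(C(O)C/C=C\Br)C=CCC=C1 | intermediate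
8 | 4-[(Z)-4-bromo-1-hydroxybut-3-en-1-yl]-4-methylcyclohexa-2,5-dien-1-one (racemic) | O=C1C=CC(C)(C(O)C/C=C\Br)C=C1 | intermediate
9 | 4-[(Z)-4-bromobut-3-enoyl]-4-methylcyclohexa-2,5-dien-1-one | O=C1C=CC(C)(C(=O)C/C=C\Br)C=C1 | intermediate
10 | (4aS,8aS)-8a-methyl-2,4a,5,8a-tetrahydronaphthalene-1,6-dione (cis-fused; C4 and C8 ketones, C1=C2 and C6=C7 alkenes) | O=C1CC=C[C@@H]2CC(=O)C=C[C@]12C | intermediate
11 | cis-8a-methyl-2,3,4,4a,5,8a-hexahydronaphthalene-1,6-dione (not isolated) | O=C1CCC[C@@H]2CC(=O)C=C[C@]12C | intermediate
12 | cis-8a-methyl-6-(triethylsilyloxy)-3,4,4a,5,8,8a-hexahydronaphthalen-1(2H)-one | O=C1CCC[C@@H]2CC(O[Si](CC)(CC)CC)=CC[C@]12C | intermediate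
13 | 1-(tert-butyldimethylsilyloxy)propan-2-one | CC(=O)CO[Si](C)(C)C(C)(C)C | starting material
14 | cis-7-[1-(tert-butyldimethylsilyloxy)-2-hydroxypropan-2-yl]-8a-methyloctahydronaphthalene-1,6-dione (mixture at C7 and the carbinol; not isolated) | O=C1CCC[C@@H]2CC(=O)C(C(C)(O)CO[Si](C)(C)C(C)(C)C)C[C@]12C | intermediate
15 | cis-3,4a-dimethyl-4a,6,7,8,8a,9-hexahydronaphtho[2,3-b]furan-5(4H)-one (8,12-epoxy-15-noreremophila-7,11-dien-4-one) | O=C1CCC[C@@H]2Cc3occ(C)c3C[C@]12C | intermediate
16 | 3-hydroxy-8,12-epoxy-15-noreremophila-7,11-dien-4-one (both C3 epimers) | O=C1C(O)CC[C@@H]2Cc3occ(C)c3C[C@]12C | intermediate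
17 | 8,12-epoxyeremophila-4(15),7,11-trien-3-ol (both C3 epimers) | C=C1C(O)CC[C@@H]2Cc3occ(C)c3C[C@]12C | intermediate
18 | 8,12-epoxyeremophila-4(15),7,11-trien-3-one | C=C1C(=O)CC[C@@H]2Cc3occ(C)c3C[C@]12C | intermediate
19 | (3R)-8,12-epoxyeremophila-4(15),7,11-trien-3-ol (3α-OH) | O[C@@H]1CC[C@@H]2Cc3occ(C)c3C[C@]2(C)C1=C | intermediate
20 | 8,12-epoxyeremophila-7,11-dien-3α-ol (4β,5β-dimethyl, 10β-H) | O[C@@H]1CC[C@@H]2Cc3occ(C)c3C[C@]2(C)[C@H]1C | intermediate
21 | (E)-non-3-en-2-one | CCCCC/C=C/C(C)=O | starting material
22 | triethyl 4-phosphonocrotonate (ethyl (E)-4-(diethoxyphosphoryl)but-2-enoate) | CCOC(=O)/C=C/CP(=O)(OCC)OCC | starting material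
23 | ethyl (2E,4E,6E)-5-methyldodeca-2,4,6-trienoate | CCCCC/C=C/C(C)=C/C=C/C(=O)OCC | intermediate
24 | (2E,4E,6E)-5-methyldodeca-2,4,6-trienoic acid | CCCCC/C=C/C(C)=C/C=C/C(=O)O | intermediate
25 | (2E,4E,6E)-5-methyldodeca-2,4,6-trienoic 2,4,6-trichlorobenzoic anhydride (not isolated) | CCCCC/C=C/C(C)=C/C=C/C(=O)OC(=O)c1c(Cl)cc(Cl)cc1Cl | intermediate
26 | 8,12-epoxyeremophila-7,11-dien-3α-yl (2E,4E,6E)-5-methyldodeca-2,4,6-trienoate | CCCCC/C=C/C(C)=C/C=C/C(=O)O[C@@H]1CC[C@@H]2Cc3occ(C)c3C[C@]2(C)[C@H]1C | intermediate
27 | 8,12-epidioxy-8,12-epoxyeremophil-7(11)-en-3α-yl trienoate (furan endoperoxide, both faces; not isolated) | CCCCC/C=C/C(C)=C/C=C/C(=O)O[C@@H]1CC[C@@H]2CC34OOC(O3)C(C)=C4C[C@]2(C)[C@H]1C | intermediate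
28 | (7(11)Z)-8,12-dioxoeremophil-7(11)-en-3α-yl trienoate (keto enal; not isolated) | CCCCC/C=C/C(C)=C/C=C/C(=O)O[C@@H]1CC[C@@H]2CC(=O)/C(=C(/C)C=O)C[C@]2(C)[C@H]1C | intermediate
29 | (7(11)Z)-12-hydroxy-8-oxoeremophil-7(11)-en-3α-yl (2E,4E,6E)-5-methyldodeca-2,4,6-trienoate | CCCCC/C=C/C(C)=C/C=C/C(=O)O[C@@H]1CC[C@@H]2CC(=O)/C(=C(/C)CO)C[C@]2(C)[C@H]1C | intermediate
30 | (7(11)Z)-8-oxo-12-(triethylsilyloxy)eremophil-7(11)-en-3α-yl (2E,4E,6E)-5-methyldodeca-2,4,6-trienoate | CCCCC/C=C/C(C)=C/C=C/C(=O)O[C@@H]1CC[C@@H]2CC(=O)/C(=C(/C)CO[Si](CC)(CC)CC)C[C@]2(C)[C@H]1C | intermediate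
31 | (7(11)Z)-8,12-bis(triethylsilyloxy)eremophila-7(11),8-dien-3α-yl trienoate (not isolated) | CCCCC/C=C/C(C)=C/C=C/C(=O)O[C@@H]1CC[C@@H]2C=C(O[Si](CC)(CC)CC)/C(=C(/C)CO[Si](CC)(CC)CC)C[C@]2(C)[C@H]1C | intermediate
32 | (7(11)Z)-8β,9β-epoxy-8α,12-bis(triethylsilyloxy)eremophil-7(11)-en-3α-yl trienoate (not isolated) | CCCCC/C=C/C(C)=C/C=C/C(=O)O[C@@H]1CC[C@@H]2[C@H]3O[C@@]3(O[Si](CC)(CC)CC)/C(=C(/C)CO[Si](CC)(CC)CC)C[C@]2(C)[C@H]1C | intermediate
33 | (3R,4R,5R,9R,10S,7(11)Z)-9,12-dihydroxy-8-oxoeremophil-7(11)-en-3-yl (2E,4E,6E)-5-methyldodeca-2,4,6-trienoate | CCCCC/C=C/C(C)=C/C=C/C(=O)O[C@@H]1CC[C@@H]2[C@@H](O)C(=O)/C(=C(/C)CO)C[C@]2(C)[C@H]1C | target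

## Step count and risks

Total step count: 21. Longest linear sequence: 19 steps (steps 1–15 and 18–21); steps 16 and 17 form the side branch to acid 24.

Least certain steps:

Step 8 (key). The most likely failures are nucleophilic loss of the acyl group of 9 with release of a phenolate, base-induced migration of the bromoalkene into conjugation with the C4 ketone before cyclisation (which destroys the Z-alkenyl halide), formate reduction of the alkenylpalladium before insertion, and incomplete discrimination of the two enone arms. The first two follow from the acidity of C3–H and from the position of the C4 ketone on the dienone. Fallback: the C4 carbonyl is carried through the cyclisation as a dioxolane. The fallback sets out from 7. Periodinane oxidation gives (Z)-4-bromo-1-(1-methylcyclohexa-2,5-dien-1-yl)but-3-en-1-one F1. Ketalisation with 1,2-bis(trimethylsilyloxy)ethane and catalytic Me3SiOTf at −78 °C gives 2-[(Z)-3-bromoprop-2-en-1-yl]-2-(1-methylcyclohexa-2,5-dien-1-yl)-1,3-dioxolane F2. The ring oxidation of step 6 gives the ketal dienone F3, which has neither a cleavable acyl group nor an acidic C3–H. The conditions of step 8 should then give the ketal of the cyclised enone F4, and aqueous acid returns 10.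

Step 12. The C3 hydroxyl may be converted into a titanium alkoxide that blocks the neighbouring carbonyl, and reaction at a ketone flanked by the quaternary C5 may be slow enough for the α-ketol to decompose at 70 °C. Fallback: a Peterson olefination from 16. Addition of Me3SiCH2MgCl in the presence of CeCl3, which is insensitive to enolisation and hindrance, gives the β-hydroxysilane diol F5; elimination with KN(SiMe3)2 returns 17.

Step 16. The new trisubstituted C4'=C5' bond may form with poor E/Z control, and the phosphonate anion may add in conjugate fashion to the enone. Fallback: a carbometalation route from 21 with defined geometry. Kinetic enolisation and phosphorylation give diethyl (E)-nona-1,3-dien-2-yl phosphate F6; elimination with LiN(i-Pr)2 gives (E)-non-3-en-1-yne F7. Zirconium-catalysed syn-carboalumination (Me3Al, (C5H5)2ZrCl2) gives the alkenylalane F8, and Negishi-type coupling with ethyl (E)-3-iodoacrylate under Pd(PPh3)4 returns 23.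

Step 19. The doubly activated alkene of 28 may suffer 1,4-reduction or over-reduction, 28 may isomerise from Z to E before it is reduced, and 29 may return to the furan on contact with acid. Fallback: reduce both carbonyls and re-oxidise one, from 26. After photooxygenation and Me2S as in step 19, NaBH4/CeCl3 (Luche conditions) reduces both carbonyls of 28 to the (Z)-ene-8,12-diol F9. Et3SiCl silylates only the primary C12 hydroxyl to give F10, and periodinane oxidation of the remaining secondary allylic C8 alcohol returns 30.

Step 21. Enolisation may go towards the γ-carbons C12 or C13 instead of C9 under the soft conditions, the dioxirane may epoxidise the triene, and the silyl ether may be lost with closure to the furan. Fallback: a radical α'-acetoxylation from 30. Mn(OAc)3 in benzene at reflux should acetoxylate the enone at C9 from the open β face to give the 9β-acetate F11. K2CO3 in MeOH at 0 °C cleaves the activated α-keto acetate in preference to the dienoate-type ester and gives the 9β-alcohol F12, and buffered HF·pyridine returns 33.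

## Further compounds

F1 | step 8 | (Z)-4-bromo-1-(1-methylcyclohexa-2,5-dien-1-yl)but-3-en-1-one | CC1(C(=O)C/C=C\Br)C=CCC=C1
F2 | step 8 | 2-[(Z)-3-bromoprop-2-en-1-yl]-2-(1-methylcyclohexa-2,5-dien-1-yl)-1,3-dioxolane | CC1(C2(C/C=C\Br)OCCO2)C=CCC=C1
F3 | step 8 | 4-{2-[(Z)-3-bromoprop-2-en-1-yl]-1,3-dioxolan-2-yl}-4-methylcyclohexa-2,5-dien-1-one | O=C1C=CC(C)(C2(C/C=C\Br)OCCO2)C=C1
F4 | step 8 | C4 ethylene ketal of 10 (cis-fused, C8 enone and C1=C2 alkene retained) | O1CCOC12CC=C[C@@H]3CC(=O)C=C[C@]23C
F5 | step 12 | 4-[(trimethylsilyl)methyl]-8,12-epoxy-15-noreremophila-7,11-diene-3,4-diol (mixture at C3 and C4) | C[Si](C)(C)CC1(O)C(O)CC[C@@H]2Cc3occ(C)c3C[C@]12C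
F6 | step 16 | diethyl (E)-nona-1,3-dien-2-yl phosphate | CCCCC/C=C/C(=C)OP(=O)(OCC)OCC
F7 | step 16 | (E)-non-3-en-1-yne | CCCCC/C=C/C#C
F8 | step 16 | dimethyl[(1E,3E)-2-methylnona-1,3-dien-1-yl]alane | CCCCC/C=C/C(C)=C/[Al](C)C
F9 | step 19 | (7(11)Z)-8,12-dihydroxyeremophil-7(11)-en-3α-yl (2E,4E,6E)-5-methyldodeca-2,4,6-trienoate (both C8 epimers) | CCCCC/C=C/C(C)=C/C=C/C(=O)O[C@@H]1CC[C@@H]2CC(O)/C(=C(/C)CO)C[C@]2(C)[C@H]1C
F10 | step 19 | (7(11)Z)-8-hydroxy-12-(triethylsilyloxy)eremophil-7(11)-en-3α-yl (2E,4E,6E)-5-methyldodeca-2,4,6-trienoate (both C8 epimers) | CCCCC/C=C/C(C)=C/C=C/C(=O)O[C@@H]1CC[C@@H]2CC(O)/C(=C(/C)CO[Si](CC)(CC)CC)C[C@]2(C)[C@H]1C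
F11 | step 21 | (7(11)Z)-9β-acetoxy-8-oxo-12-(triethylsilyloxy)eremophil-7(11)-en-3α-yl (2E,4E,6E)-5-methyldodeca-2,4,6-trienoate | CCCCC/C=C/C(C)=C/C=C/C(=O)O[C@@H]1CC[C@@H]2[C@@H](OC(C)=O)C(=O)/C(=C(/C)CO[Si](CC)(CC)CC)C[C@]2(C)[C@H]1C
F12 | step 21 | (7(11)Z)-9β-hydroxy-8-oxo-12-(triethylsilyloxy)eremophil-7(11)-en-3α-yl (2E,4E,6E)-5-methyldodeca-2,4,6-trienoate | CCCCC/C=C/C(C)=C/C=C/C(=O)O[C@@H]1CC[C@@H]2[C@@H](O)C(=O)/C(=C(/C)CO[Si](CC)(CC)CC)C[C@]2(C)[C@H]1C
A1 | alternative 1 | (2E,8E,10E)-11-(benzyloxy)-7-[(tert-butyldimethylsilyl)oxy]-3-methylundeca-2,8,10-trien-4-one | c1ccccc1CO/C=C/C=C/[C@@H](O[Si](C)(C)C(C)(C)C)CCC(=O)/C(C)=C/C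
A2 | alternative 1 | cis-fused octalone with C3 benzyl ether, C9 silyl ether, C6 ketone and C1=C2 alkene | c1ccccc1CO[C@@H]1C=C[C@@H]2[C@@H](O[Si](C)(C)C(C)(C)C)CCC(=O)[C@]2(C)[C@H]1C
A3 | alternative 2 | 3,3-dimethoxy-5,6-dimethyl-2-vinylbicyclo[2.2.2]oct-5-en-2-ol (racemic) | C=CC1(O)C(OC)(OC)C2CCC1C(C)=C2C
A4 | alternative 2 | cis-1,1-dimethoxy-4a,5-dimethyl-3,4,4a,7,8,8a-hexahydronaphthalen-2(1H)-one | C1=C(C)[C@@]2(C)CCC(=O)C(OC)(OC)[C@H]2CC1
A5 | alternative 3 | 3-[(tert-butyldimethylsilyl)oxy]-5-[3-hydroxy-2-(methoxymethoxy)-6-methylphenyl]pentan-2-yl methanesulfonate | CS(=O)(=O)O[C@H](C)[C@H](O[Si](C)(C)C(C)(C)C)CCc1c(C)ccc(O)c1OCOC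
A6 | alternative 3 | ring A-closed 2-(methoxymethoxy)cyclohexa-2,5-dienone with C3 silyl ether and cis C4 and C5 methyls | CC(C)(C)[Si](C)(C)O[C@@H]1CCC2=C(OCOC)C(=O)C=C[C@]2(C)[C@H]1C
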